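**Retrosynthetic overview**

- The only ring of the target, the 10-membered carbocycle, is closed last at C3–C4 by Pd-catalysed coupling of an (E)-alkenylalane (from a terminal alkyne, which also brings in the C5 methyl) with a (Z)-allylic acetate; desilylation and selective acetylation finish the synthesis.
- The (Z)-C1=C2 alkene, the C3 leaving group and the anti C9/C10 diol come from reductive opening of a 6-hydroxy-2H-pyran-3(6H)-one. This temporary oxygen ring is formed first and opened before the macrocyclisation.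
- The pyranone comes from Achmatowicz oxidative dearomatisation of a 2-furylcarbinol: furan supplies C10, C1, C2 and C3, and formaldehyde supplies the CH2OAc carbon by a Morita–Baylis–Hillman reaction.
- The furylcarbinol comes from Felkin addition of 2-furyltitanium to an α-branched ynal, itself made by organocatalytic Michael addition of (R)-citronellal to methyl vinyl ketone followed by methyl ketone → terminal alkyne.

Assumption: commercial (R)-(+)-citronellal supplies the side-chain stereocentre. Target atoms are called C1 (ring carbon bearing CH2OAc), C2, C3, C4=C5(CH3), C6, C7, C8 (side chain), C9 (OH), C10 (OH) and C11 (side-chain stereocentre); the target is (1Z,4E,8S,9R,10S,11R).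

**Route**

Step 1
Reactants: 1 (R)-citronellal [(3R)-3,7-dimethyloct-6-enal]; 2 methyl vinyl ketone (but-3-en-2-one)
Product: 3 (2S)-2-[(2R)-6-methylhept-5-en-2-yl]-5-oxohexanal
Conditions: (S)-2-[methoxy(diphenyl)methyl]pyrrolidine (5 mol %), ethyl 3,4-dihydroxybenzoate (20 mol %), neat, 4 °C
Reagents that add atoms: none
Why: Enamine-catalysed asymmetric Michael addition (diarylprolinol ether catalysis), in which the diphenyl(methoxy)methyl group blocks one face of the E-enamine so the enone adds from the other face and sets C8 as (S) under catalyst control, independent of the C11 methyl centre.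

Step 2
Reactants: 3 (2S)-2-[(2R)-6-methylhept-5-en-2-yl]-5-oxohexanal
Product: 4 (5S,6R)-5-(dimethoxymethyl)-6,10-dimethylundec-9-en-2-one
Conditions: HC(OMe)3, CeCl3·7H2O (10 mol %), MeOH, 0 °C → rt
Reagents that add atoms: trimethyl orthoformate, COC(OC)OC
Why: Chemoselective acetalisation of the aldehyde in the presence of the methyl ketone (Luche–Gemal conditions) masks C9 for the enolate chemistry that follows, and no stereocentre is touched.

Step 3
Reactants: 4 (5S,6R)-5-(dimethoxymethyl)-6,10-dimethylundec-9-en-2-one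
Product: 7 (2S)-2-[(2R)-6-methylhept-5-en-2-yl]hex-5-ynal, via enol diethyl phosphate 5 (not isolated), via alkynyl dimethyl acetal 6 (not isolated)
Conditions: LiN(iPr)2 (1.1 equiv), THF, −78 °C; ClP(O)(OEt)2, → rt; LiN(iPr)2 (2.3 equiv), −78 °C → rt; then 1 M HCl, THF, rt
Reagents that add atoms: water, O
Why: Negishi one-pot conversion of a methyl ketone into a terminal alkyne (kinetic enolate at CH3, enol phosphate, β-elimination), followed by acetal hydrolysis in the acidic work-up; C8 is not enolisable while masked and survives the brief dilute-acid treatment.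

Step 4
Reactants: 7 (2S)-2-[(2R)-6-methylhept-5-en-2-yl]hex-5-ynal; 8 furan
Product: 11 (1R,2S)-1-(furan-2-yl)-2-[(2R)-6-methylhept-5-en-2-yl]hex-5-yn-1-ol, via 2-furyllithium 9 (not isolated), via 2-furyltitanium triisopropoxide 10 (not isolated)
Conditions: furan, n-BuLi, THF, −78 → 0 °C; ClTi(OiPr)3, −78 °C; then 7, −78 → −20 °C
Reagents that add atoms: none
Why: Felkin–Anh-controlled 1,2-addition of a weakly basic aryltitanium reagent (the acetylenic C–H is tolerated), in which attack anti to the large branched C11 substituent gives the (1R) carbinol (C9) as the major epimer, expected about 4:1; the minor (1S) epimer is carried on and removed in step 5.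

Step 5 (key step)
Reactants: 11 (1R,2S)-1-(furan-2-yl)-2-[(2R)-6-methylhept-5-en-2-yl]hex-5-yn-1-ol
Product: 12 (2R)-2-[(5S,6R)-6,10-dimethylundec-9-en-1-yn-5-yl]-6-hydroxy-2H-pyran-3(6H)-one (anomer mixture)
Conditions: Ti(OiPr)4 (20 mol %), D-(−)-diisopropyl tartrate (24 mol %), t-BuOOH (1.0 equiv based on the (1R) epimer), 4 Å MS, CH2Cl2, −20 °C
Reagents that add atoms: tert-butyl hydroperoxide, CC(C)(C)OO
Why: Achmatowicz oxidative ring expansion run under Sharpless kinetic-resolution conditions, in which the titanium tartrate peroxide oxidises the furan of the matched (1R) carbinol much faster than that of the (1S) epimer (which is recovered and separated); the aromatic ring is destroyed, C9 is retained as (2R), the furan carbons are locked as the cis-enone C10(=O)–C1=C2–C3, and the remote alkene and alkyne are untouched because only titanium-bound carbinols are oxidised.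

Step 6
Reactants: 12 (2R)-2-[(5S,6R)-6,10-dimethylundec-9-en-1-yn-5-yl]-6-hydroxy-2H-pyran-3(6H)-one; 13 formaldehyde
Product: 14 (2R)-2-[(5S,6R)-6,10-dimethylundec-9-en-1-yn-5-yl]-6-hydroxy-4-(hydroxymethyl)-2H-pyran-3(6H)-one
Conditions: aq. HCHO (37 %), imidazole (1 equiv), THF–H2O, rt
Reagents that add atoms: none
Why: Morita–Baylis–Hillman α-hydroxymethylation of the cyclic enone (imidazole adds to C2, the enolate is trapped by formaldehyde at C1, the catalyst is expelled) installs the future CH2OAc carbon, with no new stereocentre apart from the irrelevant anomeric one.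

Step 7
Reactants: 14 (2R)-2-[(5S,6R)-6,10-dimethylundec-9-en-1-yn-5-yl]-6-hydroxy-4-(hydroxymethyl)-2H-pyran-3(6H)-one
Product: 15 (2R)-4-({[tert-butyl(dimethyl)silyl]oxy}methyl)-2-[(5S,6R)-6,10-dimethylundec-9-en-1-yn-5-yl]-6-hydroxy-2H-pyran-3(6H)-one
Conditions: TBSCl (1.05 equiv), imidazole, CH2Cl2, −20 → 0 °C
Reagents that add atoms: tert-butyldimethylsilyl chloride, CC(C)(C)[Si](C)(C)Cl
Why: The unhindered primary allylic hydroxyl is silylated faster than the secondary hemiacetal hydroxyl, which distinguishes the future CH2OAc oxygen from the future C3 leaving group.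

Step 8
Reactants: 15 (2R)-4-({[tert-butyl(dimethyl)silyl]oxy}methyl)-2-[(5S,6R)-6,10-dimethylundec-9-en-1-yn-5-yl]-6-hydroxy-2H-pyran-3(6H)-one
Product: 17 (2Z,4S,5R,6S,7R)-6-(but-3-yn-1-yl)-3-({[tert-butyl(dimethyl)silyl]oxy}methyl)-7,11-dimethyldodeca-2,10-diene-1,4,5-triol, via dihydropyranol lactol 16 (not isolated)
Conditions: NaBH4, CeCl3·7H2O, MeOH–CH2Cl2, −78 °C; then NaBH4 (3 equiv), 0 °C → rt
Reagents that add atoms: none
Why: Luche 1,2-reduction delivers hydride to the C10 carbonyl and gives the 2,3-trans alcohol, i.e. (10S) anti to the C9 oxygen; further borohydride then reduces the open hydroxy-enal form of the lactol and releases the primary C3 allylic alcohol with the Z geometry inherited from the ring.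

Step 9
Reactants: 17 (2Z,4S,5R,6S,7R)-6-(but-3-yn-1-yl)-3-({[tert-butyl(dimethyl)silyl]oxy}methyl)-7,11-dimethyldodeca-2,10-diene-1,4,5-triol
Product: 19 (2Z,4S,5R,6S,7R)-6-(but-3-yn-1-yl)-3-({[tert-butyl(dimethyl)silyl]oxy}methyl)-7,11-dimethyl-4,5-bis[(triethylsilyl)oxy]dodeca-2,10-dien-1-yl acetate, via primary monoacetate 18 (not isolated)
Conditions: AcCl (1.05 equiv), 2,4,6-collidine, CH2Cl2, −78 °C; then TESOTf (2.5 equiv), −78 → 0 °C
Reagents that add atoms: acetyl chloride, CC(=O)Cl; triethylsilyl trifluoromethanesulfonate, CC[Si](CC)(CC)OS(=O)(=O)C(F)(F)F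
Why: Collidine-mediated acetylation at −78 °C is selective for the primary allylic hydroxyl (the C3 leaving group), and silylating both secondary hydroxyls in the same pot prevents the C10 oxygen from closing a 2,5-dihydrofuran onto C3 later.

Step 10
Reactants: 19 (2Z,4S,5R,6S,7R)-6-(but-3-yn-1-yl)-3-({[tert-butyl(dimethyl)silyl]oxy}methyl)-7,11-dimethyl-4,5-bis[(triethylsilyl)oxy]dodeca-2,10-dien-1-yl acetate
Product: 21 tert-butyl({(1Z,4E,8S,9R,10S)-5-methyl-8-[(2R)-6-methylhept-5-en-2-yl]-9,10-bis[(triethylsilyl)oxy]cyclodeca-1,4-dien-1-yl}methoxy)dimethylsilane, via alkenyldimethylalane 20 (not isolated)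
Conditions: AlMe3 (2.5 equiv), Cp2ZrCl2 (0.25 equiv), H2O (1.2 equiv), CH2Cl2, −23 °C; volatiles removed; then slow addition to Pd(PPh3)4 (10 mol %), THF, 2 mM, 40 °C
Reagents that add atoms: trimethylaluminium, C[Al](C)C
Why: Proposed new method: a ring-closing version of Negishi's Zr-catalysed methylalumination / Pd-catalysed alkenyl–allyl coupling, in which syn addition of Me–Al (methyl on the internal carbon) fixes the (E)-C4=C5 alkene, zerovalent palladium ionises the primary allylic acetate, and the alkenyl group is transferred to the less hindered allyl terminus C3 with retention of the Z geometry at C1=C2; the closest known reaction is the intermolecular alane–geranyl/neryl coupling, which gives 1,4-dienes with ≥98 % retention of both alkene geometries.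

Step 11
Reactants: 21 tert-butyl({(1Z,4E,8S,9R,10S)-5-methyl-8-[(2R)-6-methylhept-5-en-2-yl]-9,10-bis[(triethylsilyl)oxy]cyclodeca-1,4-dien-1-yl}methoxy)dimethylsilane
Product: 22 (1S,2R,3S,6E,9Z)-10-(hydroxymethyl)-6-methyl-3-[(2R)-6-methylhept-5-en-2-yl]cyclodeca-6,9-diene-1,2-diol
Conditions: HF·pyridine, pyridine, THF, 0 °C → rt
Reagents that add atoms: none
Why: Buffered fluoride cleaves all three silyl ethers without the strong acid that would trigger transannular cyclisation or isomerisation of the skipped diene.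

Step 12
Reactants: 22 (1S,2R,3S,6E,9Z)-10-(hydroxymethyl)-6-methyl-3-[(2R)-6-methylhept-5-en-2-yl]cyclodeca-6,9-diene-1,2-diol
Product: 23 [(1Z,4E,8S,9R,10S)-9,10-dihydroxy-5-methyl-8-[(2R)-6-methylhept-5-en-2-yl]cyclodeca-1,4-dien-1-yl]methyl acetate
Conditions: AcCl (1.1 equiv), 2,4,6-collidine, CH2Cl2, −78 °C
Reagents that add atoms: acetyl chloride, CC(=O)Cl
Why: Low-temperature collidine-mediated acetylation is selective for the primary allylic hydroxyl over the two secondary hydroxyls and gives the target.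

**Compound list**

1 | (R)-citronellal, (3R)-3,7-dimethyloct-6-enal | C[C@H](CCC=C(C)C)CC=O | starting material
2 | methyl vinyl ketone, but-3-en-2-one | CC(=O)C=C | starting material
3 | (2S)-2-[(2R)-6-methylhept-5-en-2-yl]-5-oxohexanal | O=C[C@@H](CCC(C)=O)[C@H](C)CCC=C(C)C | intermediate
4 | (5S,6R)-5-(dimethoxymethyl)-6,10-dimethylundec-9-en-2-one | COC(OC)[C@@H](CCC(C)=O)[C@H](C)CCC=C(C)C | intermediate
5 | diethyl (5S,6R)-5-(dimethoxymethyl)-6,10-dimethylundeca-1,9-dien-2-yl phosphate | COC(OC)[C@@H](CCC(=C)OP(=O)(OCC)OCC)[C@H](C)CCC=C(C)C | intermediate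
6 | (5S,6R)-5-(dimethoxymethyl)-6,10-dimethylundec-9-en-1-yne | COC(OC)[C@@H](CCC#C)[C@H](C)CCC=C(C)C | intermediate
7 | (2S)-2-[(2R)-6-methylhept-5-en-2-yl]hex-5-ynal | O=C[C@@H](CCC#C)[C@H](C)CCC=C(C)C | intermediate
8 | furan | c1ccoc1 | starting material
9 | 2-furyllithium | [Li]c1ccco1 | intermediate
10 | 2-furyltitanium triisopropoxide | CC(C)O[Ti](OC(C)C)(OC(C)C)c1ccco1 | intermediate
11 | (1R,2S)-1-(furan-2-yl)-2-[(2R)-6-methylhept-5-en-2-yl]hex-5-yn-1-ol | O[C@@H](c1ccco1)[C@@H](CCC#C)[C@H](C)CCC=C(C)C | intermediate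
12 | (2R)-2-[(5S,6R)-6,10-dimethylundec-9-en-1-yn-5-yl]-6-hydroxy-2H-pyran-3(6H)-one, anomer mixture | OC1C=CC(=O)[C@H](O1)[C@@H](CCC#C)[C@H](C)CCC=C(C)C | intermediate
13 | formaldehyde | C=O | starting material
14 | (2R)-2-[(5S,6R)-6,10-dimethylundec-9-en-1-yn-5-yl]-6-hydroxy-4-(hydroxymethyl)-2H-pyran-3(6H)-one | OC1C=C(CO)C(=O)[C@H](O1)[C@@H](CCC#C)[C@H](C)CCC=C(C)C | intermediate
15 | (2R)-4-({[tert-butyl(dimethyl)silyl]oxy}methyl)-2-[(5S,6R)-6,10-dimethylundec-9-en-1-yn-5-yl]-6-hydroxy-2H-pyran-3(6H)-one | OC1C=C(CO[Si](C)(C)C(C)(C)C)C(=O)[C@H](O1)[C@@H](CCC#C)[C@H](C)CCC=C(C)C | intermediate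
16 | (2R,3S)-4-({[tert-butyl(dimethyl)silyl]oxy}methyl)-2-[(5S,6R)-6,10-dimethylundec-9-en-1-yn-5-yl]-3,6-dihydro-2H-pyran-3,6-diol | OC1C=C(CO[Si](C)(C)C(C)(C)C)[C@H](O)[C@H](O1)[C@@H](CCC#C)[C@H](C)CCC=C(C)C | intermediate
17 | (2Z,4S,5R,6S,7R)-6-(but-3-yn-1-yl)-3-({[tert-butyl(dimethyl)silyl]oxy}methyl)-7,11-dimethyldodeca-2,10-diene-1,4,5-triol | OC/C=C(/CO[Si](C)(C)C(C)(C)C)[C@H](O)[C@H](O)[C@@H](CCC#C)[C@H](C)CCC=C(C)C | intermediate
18 | (2Z,4S,5R,6S,7R)-6-(but-3-yn-1-yl)-3-({[tert-butyl(dimethyl)silyl]oxy}methyl)-4,5-dihydroxy-7,11-dimethyldodeca-2,10-dien-1-yl acetate | CC(=O)OC/C=C(/CO[Si](C)(C)C(C)(C)C)[C@H](O)[C@H](O)[C@@H](CCC#C)[C@H](C)CCC=C(C)C | intermediate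
19 | (2Z,4S,5R,6S,7R)-6-(but-3-yn-1-yl)-3-({[tert-butyl(dimethyl)silyl]oxy}methyl)-7,11-dimethyl-4,5-bis[(triethylsilyl)oxy]dodeca-2,10-dien-1-yl acetate | CC(=O)OC/C=C(/CO[Si](C)(C)C(C)(C)C)[C@H](O[Si](CC)(CC)CC)[C@H](O[Si](CC)(CC)CC)[C@@H](CCC#C)[C@H](C)CCC=C(C)C | intermediate
20 | (2Z,4S,5R,6S,7R)-3-({[tert-butyl(dimethyl)silyl]oxy}methyl)-6-[(3E)-4-(dimethylalumanyl)-3-methylbut-3-en-1-yl]-7,11-dimethyl-4,5-bis[(triethylsilyl)oxy]dodeca-2,10-dien-1-yl acetate | CC(=O)OC/C=C(/CO[Si](C)(C)C(C)(C)C)[C@H](O[Si](CC)(CC)CC)[C@H](O[Si](CC)(CC)CC)[C@@H](CC/C(C)=C/[Al](C)C)[C@H](C)CCC=C(C)C | intermediate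
21 | tert-butyl({(1Z,4E,8S,9R,10S)-5-methyl-8-[(2R)-6-methylhept-5-en-2-yl]-9,10-bis[(triethylsilyl)oxy]cyclodeca-1,4-dien-1-yl}methoxy)dimethylsilane | CC(C)(C)[Si](C)(C)OC/C1=C/C/C=C(\C)CC[C@@H]([C@H](C)CCC=C(C)C)[C@@H](O[Si](CC)(CC)CC)[C@H]1O[Si](CC)(CC)CC | intermediate
22 | (1S,2R,3S,6E,9Z)-10-(hydroxymethyl)-6-methyl-3-[(2R)-6-methylhept-5-en-2-yl]cyclodeca-6,9-diene-1,2-diol | OC/C1=C/C/C=C(\C)CC[C@@H]([C@H](C)CCC=C(C)C)[C@@H](O)[C@H]1O | intermediate
23 | [(1Z,4E,8S,9R,10S)-9,10-dihydroxy-5-methyl-8-[(2R)-6-methylhept-5-en-2-yl]cyclodeca-1,4-dien-1-yl]methyl acetate | CC(=O)OC/C1=C/C/C=C(\C)CC[C@@H]([C@H](C)CCC=C(C)C)[C@@H](O)[C@H]1O | target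

**Step count and risks**

Total step count: 12. Longest linear sequence: 12 steps, from (R)-citronellal; furan, methyl vinyl ketone and formaldehyde enter as purchased reagents.

The three steps most likely to fail:

1. Step 10 (ring closure). Forming a 10-membered ring by alkenyl transfer to a π-allylpalladium is unprecedented; methyl transfer from residual AlMe3, oligomerisation and Z → E scrambling of the allyl unit may compete. Fallback: setting out from 19, the alkyne is methylaluminated as before and the alkenylalane 20 is quenched with 2-methoxy-4,4,5,5-tetramethyl-1,3,2-dioxaborolane to give the isolable (E)-alkenyl pinacol boronate F1. All aluminium reagents are thereby removed before ring closure, and an intramolecular Suzuki–Miyaura alkenyl–allyl coupling (Pd(PPh3)4, K3PO4, THF–H2O, 60 °C, 1 mM) comes back to the route at 21.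

2. Step 6 (Baylis–Hillman on the free lactol). The unprotected 6-hydroxypyranone is base-sensitive and may open or rearrange under the nucleophilic catalyst. Fallback: setting out from 7, the C1 substituent is brought in with the heteroarene instead. The commercial furan-3-ylmethanol F2 is doubly lithiated (n-BuLi, 2.2 equiv; alkoxide-directed C2 lithiation), transmetallated with ClTi(OiPr)3 and added to 7 to give the diol F3. Selective silylation of its primary hydroxyl (TBSCl, imidazole) gives the silyl ether F4, and the same tartrate-controlled Achmatowicz oxidation comes back to the route at 15.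

3. Step 8 (one-pot reduction). The hydride facial selectivity on an equilibrating anomer mixture, methyl-glycoside formation in CeCl3/MeOH and incomplete lactol reduction are all uncertain. Fallback: setting out from 15, the lactol is first locked as its 2,6-trans anomeric pivalate F5 (PivCl, Et3N, DMAP, −78 °C). Luche reduction of this single axial-ester anomer, the well-behaved case for trans-selective hydride delivery, gives the allylic alcohol F6. LiBH4 (THF–MeOH) then cleaves the anomeric ester reductively and reduces the liberated lactol, coming back to the route at 17.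

Further compounds
F1 | step 10 | (2Z,4S,5R,6S,7R)-3-({[tert-butyl(dimethyl)silyl]oxy}methyl)-7,11-dimethyl-6-[(3E)-3-methyl-4-(4,4,5,5-tetramethyl-1,3,2-dioxaborolan-2-yl)but-3-en-1-yl]-4,5-bis[(triethylsilyl)oxy]dodeca-2,10-dien-1-yl acetate | CC(=O)OC/C=C(/CO[Si](C)(C)C(C)(C)C)[C@H](O[Si](CC)(CC)CC)[C@H](O[Si](CC)(CC)CC)[C@@H](CC/C(C)=C/B1OC(C)(C)C(C)(C)O1)[C@H](C)CCC=C(C)C
F2 | step 6 | furan-3-ylmethanol | OCc1ccoc1
F3 | step 6 | (1R,2S)-1-[3-(hydroxymethyl)furan-2-yl]-2-[(2R)-6-methylhept-5-en-2-yl]hex-5-yn-1-ol | OCc1ccoc1[C@H](O)[C@@H](CCC#C)[C@H](C)CCC=C(C)C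
F4 | step 6 | (1R,2S)-1-[3-({[tert-butyl(dimethyl)silyl]oxy}methyl)furan-2-yl]-2-[(2R)-6-methylhept-5-en-2-yl]hex-5-yn-1-ol | CC(C)(C)[Si](C)(C)OCc1ccoc1[C@H](O)[C@@H](CCC#C)[C@H](C)CCC=C(C)C
F5 | step 8 | (2R)-4-({[tert-butyl(dimethyl)silyl]oxy}methyl)-2-[(5S,6R)-6,10-dimethylundec-9-en-1-yn-5-yl]-3-oxo-3,6-dihydro-2H-pyran-6-yl 2,2-dimethylpropanoate, 2,6-trans | CC(C)(C)C(=O)O[C@@H]1C=C(CO[Si](C)(C)C(C)(C)C)C(=O)[C@H](O1)[C@@H](CCC#C)[C@H](C)CCC=C(C)C
F6 | step 8 | (2R,3S)-4-({[tert-butyl(dimethyl)silyl]oxy}methyl)-2-[(5S,6R)-6,10-dimethylundec-9-en-1-yn-5-yl]-3-hydroxy-3,6-dihydro-2H-pyran-6-yl 2,2-dimethylpropanoate, 2,6-trans | CC(C)(C)C(=O)O[C@@H]1C=C(CO[Si](C)(C)C(C)(C)C)[C@H](O)[C@H](O1)[C@@H](CCC#C)[C@H](C)CCC=C(C)C
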